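**Retrosynthetic overview**
- The target is opened last at the two indole nitrogens (N-benzyl and N-silyl), which leads back to the N1-benzyl 5-hydroxyindole 20.
- Key disconnection: C3–C3a and N1–C7a of the hydroxyindole, giving enamine 17 and 1,4-benzoquinone. It rests on the carbocycle of that indole, which carries hydrogen at C4, C6 and C7 and oxygen at C5, para to the nitrogen-bearing C7a. This is the substitution pattern of 1,4-benzoquinone, and C3 holds the central arene, so it maps onto the enamine beta-carbon.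
- Enamine 17 comes from arylacetaldehyde 15, made from aryl bromide 11 by bromine–lithium exchange, oxirane opening and oxidation.
- Bromide 11 comes from a mono-Negishi coupling of a 6-prenylindol-3-ylzinc reagent (from 6-bromoindole) with 1,4-dibromo-2,3,5,6-tetramethoxybenzene.
- Ring order: the central benzene ring and the prenylindole are bought; the only ring built is the pyrrole ring of the hydroxyindole (step 9), fused onto the quinone-derived carbocycle.

Key step: step 9

Assumption: the condensation product of aldehyde 15 with benzylamine is treated as one compound and drawn as its trans enamine tautomer 17, which equilibrates in solution with the N-benzyl aldimine.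

**Step 1**
Reactants: 1 1,2,4,5-tetramethoxybenzene
Product: 2 1,4-dibromo-2,3,5,6-tetramethoxybenzene
Conditions: Br2 (2.2 equiv), CH2Cl2, 0 °C → rt
Reagents that add atoms: bromine, BrBr
Why: Twofold electrophilic aromatic bromination, in which the two remaining ring C–H positions, para to each other and each flanked by two methoxy groups, are the only sites available, so a single dibromide should result.

**Step 2**
Reactants: 3 6-bromo-1H-indole
Product: 4 6-bromo-1-(triisopropylsilyl)-1H-indole
Conditions: NaH, THF, 0 °C; TIPSCl, 0 °C → rt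
Reagents that add atoms: triisopropylsilyl chloride, CC(C)[Si](Cl)(C(C)C)C(C)C
Why: N-silylation of the sodium indolide, where the bulky silyl group masks N–H and shields C2 so that the later lithiations stay at C6 and C3.

**Step 3**
Reactants: 4 6-bromo-1-(triisopropylsilyl)-1H-indole; 5 1-bromo-3-methylbut-2-ene (prenyl bromide)
Product: 7 6-(3-methylbut-2-en-1-yl)-1-(triisopropylsilyl)-1H-indole, via 6-lithioindole 6 (not isolated)
Conditions: t-BuLi (2.05 equiv), THF, −78 °C; then 5 (1.5 equiv), −78 °C → rt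
Reagents that add atoms: none
Why: Bromine–lithium exchange is faster than any deprotonation at −78 °C, and the aryllithium should displace the primary allylic bromide by SN2 alkylation to give the linear prenyl arene.

**Step 4**
Reactants: 7 6-(3-methylbut-2-en-1-yl)-1-(triisopropylsilyl)-1H-indole
Product: 8 3-bromo-6-(3-methylbut-2-en-1-yl)-1-(triisopropylsilyl)-1H-indole
Conditions: NBS (1.0 equiv), THF, −78 °C
Reagents that add atoms: N-bromosuccinimide, O=C1CCC(=O)N1Br
Why: Electrophilic aromatic bromination of a 1-silylindole takes place at C3, its most nucleophilic carbon, and at −78 °C this should be much faster than attack of the reagent on the trisubstituted alkene.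

**Step 5**
Reactants: 8 3-bromo-6-(3-methylbut-2-en-1-yl)-1-(triisopropylsilyl)-1H-indole; 2 1,4-dibromo-2,3,5,6-tetramethoxybenzene
Product: 11 3-(4-bromo-2,3,5,6-tetramethoxyphenyl)-6-(3-methylbut-2-en-1-yl)-1-(triisopropylsilyl)-1H-indole, via 3-lithioindole 9 (not isolated), via indol-3-ylzinc chloride 10 (not isolated)
Conditions: t-BuLi (2.0 equiv), THF, −78 °C; ZnCl2 (1.1 equiv), −78 °C → rt; then 2 (3 equiv), Pd(OAc)2 (5 mol%), SPhos (10 mol%), THF, 60 °C
Reagents that add atoms: none
Why: Halogen–lithium exchange, transmetalation to zinc and Negishi cross-coupling, in which the silyl group keeps the lithium at C3, the SPhos-ligated palladium catalyst should accept the bromide flanked by two methoxy groups, and the threefold excess of symmetrical 2 should hold the coupling at the mono stage.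

**Step 6**
Reactants: 11 3-(4-bromo-2,3,5,6-tetramethoxyphenyl)-6-(3-methylbut-2-en-1-yl)-1-(triisopropylsilyl)-1H-indole; 12 oxirane
Product: 14 2-{2,3,5,6-tetramethoxy-4-[6-(3-methylbut-2-en-1-yl)-1-(triisopropylsilyl)-1H-indol-3-yl]phenyl}ethan-1-ol, via aryllithium 13 (not isolated)
Conditions: t-BuLi (2.0 equiv), THF, −78 °C; 12 (5 equiv), −78 → 0 °C; H2O
Reagents that add atoms: none
Why: Bromine–lithium exchange outruns deprotonation of the prenyl methylene at −78 °C, and the aryllithium, flanked by two methoxy groups, should open oxirane at carbon (SN2 epoxide opening) to add the two-carbon alcohol chain.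

**Step 7**
Reactants: 14 2-{2,3,5,6-tetramethoxy-4-[6-(3-methylbut-2-en-1-yl)-1-(triisopropylsilyl)-1H-indol-3-yl]phenyl}ethan-1-ol
Product: 15 2-{2,3,5,6-tetramethoxy-4-[6-(3-methylbut-2-en-1-yl)-1-(triisopropylsilyl)-1H-indol-3-yl]phenyl}acetaldehyde
Conditions: Dess–Martin periodinane (1.2 equiv), CH2Cl2, 0 °C → rt
Reagents that add atoms: none
Why: Dess–Martin oxidation of a primary alcohol stops at the aldehyde under non-aqueous, near-neutral conditions that the silylindole, the prenyl alkene and the enolisable arylacetaldehyde should tolerate.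

**Step 8**
Reactants: 15 2-{2,3,5,6-tetramethoxy-4-[6-(3-methylbut-2-en-1-yl)-1-(triisopropylsilyl)-1H-indol-3-yl]phenyl}acetaldehyde; 16 benzylamine
Product: 17 (E)-N-benzyl-2-{2,3,5,6-tetramethoxy-4-[6-(3-methylbut-2-en-1-yl)-1-(triisopropylsilyl)-1H-indol-3-yl]phenyl}ethen-1-amine (trans enamine, tautomer of the N-benzyl aldimine)
Conditions: BnNH2 (1.0 equiv), 4 Å MS, CH2Cl2, rt; filtered, concentrated, used crude
Reagents that add atoms: none
Why: Condensation of an aldehyde with a primary amine under dehydration gives the aldimine, which tautomerises to the aryl-conjugated secondary enamine (imine–enamine tautomerism), and exactly one equivalent of amine leaves none free to attack the quinone in the next step.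

**Step 9**
Reactants: 17 (E)-N-benzyl-2-{2,3,5,6-tetramethoxy-4-[6-(3-methylbut-2-en-1-yl)-1-(triisopropylsilyl)-1H-indol-3-yl]phenyl}ethen-1-amine; 18 1,4-benzoquinone
Product: 20 1-benzyl-3-{2,3,5,6-tetramethoxy-4-[6-(3-methylbut-2-en-1-yl)-1-(triisopropylsilyl)-1H-indol-3-yl]phenyl}-1H-indol-5-ol, via hydroquinone C-adduct 19 (not isolated)
Conditions: 18 (1.2 equiv), MeNO2, rt, Ar, dark
Reagents that add atoms: none
Why: Proposed new method: the enamine beta-carbon, which already carries the tetramethoxyphenyl ring, should add in Michael fashion to a C–H carbon of the quinone and give hydroquinone 19 after tautomerisation (C3–C3a); a second quinone molecule oxidises 19 to its quinone, the enamine nitrogen attacks the neighbouring quinone carbonyl carbon in a 5-exo-trig closure (N1–C7a), water is lost, and the resulting 5-oxoindolium ion is reduced by the hydroquinone formed earlier, so the overall change is redox-neutral and releases only water. The closest known reaction type is the Nenitzescu 5-hydroxyindole synthesis from benzoquinone and N-alkyl beta-aminocrotonates or beta-aminoacrylates, which has not been shown for an enamine whose beta-carbon bears an aryl group instead of an electron-withdrawing group. No stereocenter is formed, the four C–H carbons of the unsubstituted quinone are equivalent so no positional choice arises, and the C5 hydroxyl is delivered free. The step needs carbon over nitrogen attack of the enamine on the quinone and nitrogen over oxygen closure. These are favoured by the soft enamine carbon, by the N–H that lets the adduct return to an enamine whose nitrogen can reach the carbonyl, by the absence of acid (which would drive oxygen closure and loss of benzylamine to a benzofuran), by the slight excess of quinone and by the polar nitromethane medium. The triisopropylsilyl group keeps N1 and C2 of the prenylindole from adding to the quinone.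

**Step 10**
Reactants: 20 1-benzyl-3-{2,3,5,6-tetramethoxy-4-[6-(3-methylbut-2-en-1-yl)-1-(triisopropylsilyl)-1H-indol-3-yl]phenyl}-1H-indol-5-ol
Product: 21 1-benzyl-3-{2,3,5,6-tetramethoxy-4-[6-(3-methylbut-2-en-1-yl)-1H-indol-3-yl]phenyl}-1H-indol-5-ol
Conditions: Bu4NF (3 equiv), THF, 0 °C → rt
Reagents that add atoms: none
Why: Fluoride-induced N-desilylation, driven by the strong Si–F bond, should free the prenylindole N–H without touching the N-benzyl group, the phenol or the alkene.

**Step 11**
Reactants: 21 1-benzyl-3-{2,3,5,6-tetramethoxy-4-[6-(3-methylbut-2-en-1-yl)-1H-indol-3-yl]phenyl}-1H-indol-5-ol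
Product: 22 3-{2,3,5,6-tetramethoxy-4-[6-(3-methylbut-2-en-1-yl)-1H-indol-3-yl]phenyl}-1H-indol-5-ol (target)
Conditions: Na, NH3(l)/THF, −78 °C; NH4Cl
Reagents that add atoms: none
Why: Dissolving-metal reductive N-debenzylation, in which electron transfer to the N-benzyl group fragments the C–N bond to the indolide and toluene, while the phenoxide and indolide anions resist ring reduction and the isolated trisubstituted alkene is not reduced.

**Compound list**
1 | 1,2,4,5-tetramethoxybenzene | COc1cc(OC)c(OC)cc1OC | starting material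
2 | 1,4-dibromo-2,3,5,6-tetramethoxybenzene | COc1c(Br)c(OC)c(OC)c(Br)c1OC | intermediate
3 | 6-bromo-1H-indole | Brc1ccc2cc[nH]c2c1 | starting material
4 | 6-bromo-1-(triisopropylsilyl)-1H-indole | CC(C)[Si](C(C)C)(C(C)C)n1ccc2ccc(Br)cc21 | intermediate
5 | 1-bromo-3-methylbut-2-ene (prenyl bromide) | CC(C)=CCBr | starting material
6 | 6-lithio-1-(triisopropylsilyl)-1H-indole | CC(C)[Si](C(C)C)(C(C)C)n1ccc2ccc([Li])cc21 | intermediate (not isolated)
7 | 6-(3-methylbut-2-en-1-yl)-1-(triisopropylsilyl)-1H-indole | CC(C)=CCc1ccc2ccn([Si](C(C)C)(C(C)C)C(C)C)c2c1 | intermediate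
8 | 3-bromo-6-(3-methylbut-2-en-1-yl)-1-(triisopropylsilyl)-1H-indole | CC(C)=CCc1ccc2c(Br)cn([Si](C(C)C)(C(C)C)C(C)C)c2c1 | intermediate
9 | 3-lithio-6-(3-methylbut-2-en-1-yl)-1-(triisopropylsilyl)-1H-indole | CC(C)=CCc1ccc2c([Li])cn([Si](C(C)C)(C(C)C)C(C)C)c2c1 | intermediate (not isolated)
10 | [6-(3-methylbut-2-en-1-yl)-1-(triisopropylsilyl)-1H-indol-3-yl]zinc chloride | CC(C)=CCc1ccc2c([Zn]Cl)cn([Si](C(C)C)(C(C)C)C(C)C)c2c1 | intermediate (not isolated)
11 | 3-(4-bromo-2,3,5,6-tetramethoxyphenyl)-6-(3-methylbut-2-en-1-yl)-1-(triisopropylsilyl)-1H-indole | COc1c(Br)c(OC)c(OC)c(-c2cn([Si](C(C)C)(C(C)C)C(C)C)c3cc(CC=C(C)C)ccc23)c1OC | intermediate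
12 | oxirane | C1CO1 | starting material
13 | {2,3,5,6-tetramethoxy-4-[6-(3-methylbut-2-en-1-yl)-1-(triisopropylsilyl)-1H-indol-3-yl]phenyl}lithium | COc1c([Li])c(OC)c(OC)c(-c2cn([Si](C(C)C)(C(C)C)C(C)C)c3cc(CC=C(C)C)ccc23)c1OC | intermediate (not isolated)
14 | 2-{2,3,5,6-tetramethoxy-4-[6-(3-methylbut-2-en-1-yl)-1-(triisopropylsilyl)-1H-indol-3-yl]phenyl}ethan-1-ol | COc1c(CCO)c(OC)c(OC)c(-c2cn([Si](C(C)C)(C(C)C)C(C)C)c3cc(CC=C(C)C)ccc23)c1OC | intermediate
15 | 2-{2,3,5,6-tetramethoxy-4-[6-(3-methylbut-2-en-1-yl)-1-(triisopropylsilyl)-1H-indol-3-yl]phenyl}acetaldehyde | COc1c(CC=O)c(OC)c(OC)c(-c2cn([Si](C(C)C)(C(C)C)C(C)C)c3cc(CC=C(C)C)ccc23)c1OC | intermediate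
16 | benzylamine | NCc1ccccc1 | starting material
17 | (E)-N-benzyl-2-{2,3,5,6-tetramethoxy-4-[6-(3-methylbut-2-en-1-yl)-1-(triisopropylsilyl)-1H-indol-3-yl]phenyl}ethen-1-amine (trans enamine, in equilibrium with the aldimine) | COc1c(/C=C/NCc2ccccc2)c(OC)c(OC)c(-c2cn([Si](C(C)C)(C(C)C)C(C)C)c3cc(CC=C(C)C)ccc23)c1OC | intermediate
18 | 1,4-benzoquinone | O=C1C=CC(=O)C=C1 | starting material
19 | 2-[2-(benzylamino)-1-{2,3,5,6-tetramethoxy-4-[6-(3-methylbut-2-en-1-yl)-1-(triisopropylsilyl)-1H-indol-3-yl]phenyl}ethenyl]benzene-1,4-diol (enamine tautomer, alkene geometry mobile) | COc1c(C(=CNCc2ccccc2)c2cc(O)ccc2O)c(OC)c(OC)c(-c2cn([Si](C(C)C)(C(C)C)C(C)C)c3cc(CC=C(C)C)ccc23)c1OC | intermediate (not isolated)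
20 | 1-benzyl-3-{2,3,5,6-tetramethoxy-4-[6-(3-methylbut-2-en-1-yl)-1-(triisopropylsilyl)-1H-indol-3-yl]phenyl}-1H-indol-5-ol | Oc1ccc2c(c1)c(-c1c(OC)c(OC)c(-c3cn([Si](C(C)C)(C(C)C)C(C)C)c4cc(CC=C(C)C)ccc34)c(OC)c1OC)cn2Cc1ccccc1 | intermediate
21 | 1-benzyl-3-{2,3,5,6-tetramethoxy-4-[6-(3-methylbut-2-en-1-yl)-1H-indol-3-yl]phenyl}-1H-indol-5-ol | Oc1ccc2c(c1)c(-c1c(OC)c(OC)c(-c3c[nH]c4cc(CC=C(C)C)ccc34)c(OC)c1OC)cn2Cc1ccccc1 | intermediate
22 | 3-{2,3,5,6-tetramethoxy-4-[6-(3-methylbut-2-en-1-yl)-1H-indol-3-yl]phenyl}-1H-indol-5-ol | COc1c(OC)c(-c2c[nH]c3ccc(O)cc23)c(OC)c(OC)c1-c1c[nH]c2cc(CC=C(C)C)ccc12 | target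

**Step count**
Total: 11 steps. Longest linear sequence: 10 steps (steps 2 to 11, from 6-bromoindole).

**Steps most likely to fail**

1. Step 9 (proposed annulation). The adduct may close through the hydroquinone oxygen onto the imine carbon and lose benzylamine, the enamine may attack the quinone through nitrogen, the quinone may oxidise the electron-rich enamine, or too little enamine tautomer may be present.
Fallback (known chemistry, sets out from 11 and comes back at 22): the hydroxyindole would be brought in ready-made by a second Negishi coupling. Commercial 5-hydroxyindole (Oc1ccc2[nH]ccc2c1) would be silylated on oxygen and nitrogen (NaH, TIPSCl, THF) to 1-(triisopropylsilyl)-5-[(triisopropylsilyl)oxy]-1H-indole F1. Bromination at C3 (NBS, THF, −78 °C) would give 3-bromo-1-(triisopropylsilyl)-5-[(triisopropylsilyl)oxy]-1H-indole F2. Treatment with t-BuLi would give the 3-lithio compound F3, and ZnCl2 the indol-3-ylzinc chloride F4. Coupling of F4 with bromide 11 under the Pd(OAc)2/SPhos conditions of step 5 would give the tris-silylated bis-indole F5, and Bu4NF in THF would remove all three silyl groups to give 22.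

2. Step 5 (mono-Negishi coupling). Coupling may run on at the second C–Br bond, or oxidative addition at the hindered, electron-rich bromide may be sluggish.
Fallback (sets out from 2 and zinc reagent 10, comes back at 11): the two halogens would be differentiated before coupling. One bromine–lithium exchange on 2 (n-BuLi, 1.0 equiv, THF, −78 °C) would give (4-bromo-2,3,5,6-tetramethoxyphenyl)lithium F6, and iodine would convert it into 1-bromo-4-iodo-2,3,5,6-tetramethoxybenzene F7. Negishi coupling of F7 with 10 (Pd(PPh3)4, THF, rt to 50 °C) should take place at the C–I bond only and give 11.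

3. Step 11 (reductive debenzylation). The sodium amide formed may move the prenyl double bond into conjugation with the ring, a methoxy group of the crowded central ring may be lost reductively, or a ring may be reduced on quenching.
Fallback (sets out from 15, comes back at 22): a base-labile nitrogen substituent would replace benzyl. Aldehyde 15 would be condensed with commercial 2-(phenylsulfonyl)ethan-1-amine (NCCS(=O)(=O)c1ccccc1) to the trans enamine (E)-N-[2-(phenylsulfonyl)ethyl]-2-{2,3,5,6-tetramethoxy-4-[6-(3-methylbut-2-en-1-yl)-1-(triisopropylsilyl)-1H-indol-3-yl]phenyl}ethen-1-amine F8. Annulation with 18 as in step 9 would give the 1-[2-(phenylsulfonyl)ethyl]-5-hydroxyindole F9, and Bu4NF would desilylate it to F10. Potassium tert-butoxide in DMF at rt would then release 22 by retro-Michael (E1cB) loss of phenyl vinyl sulfone.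

**Further compounds**
F1 | step 9 | 1-(triisopropylsilyl)-5-[(triisopropylsilyl)oxy]-1H-indole | CC(C)[Si](Oc1ccc2c(ccn2[Si](C(C)C)(C(C)C)C(C)C)c1)(C(C)C)C(C)C
F2 | step 9 | 3-bromo-1-(triisopropylsilyl)-5-[(triisopropylsilyl)oxy]-1H-indole | CC(C)[Si](Oc1ccc2c(c(Br)cn2[Si](C(C)C)(C(C)C)C(C)C)c1)(C(C)C)C(C)C
F3 | step 9 | 3-lithio-1-(triisopropylsilyl)-5-[(triisopropylsilyl)oxy]-1H-indole | CC(C)[Si](Oc1ccc2c(c([Li])cn2[Si](C(C)C)(C(C)C)C(C)C)c1)(C(C)C)C(C)C
F4 | step 9 | {1-(triisopropylsilyl)-5-[(triisopropylsilyl)oxy]-1H-indol-3-yl}zinc chloride | CC(C)[Si](Oc1ccc2c(c([Zn]Cl)cn2[Si](C(C)C)(C(C)C)C(C)C)c1)(C(C)C)C(C)C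
F5 | step 9 | 3-{2,3,5,6-tetramethoxy-4-[6-(3-methylbut-2-en-1-yl)-1-(triisopropylsilyl)-1H-indol-3-yl]phenyl}-1-(triisopropylsilyl)-5-[(triisopropylsilyl)oxy]-1H-indole | CC(C)[Si](Oc1ccc2c(c1)c(-c1c(OC)c(OC)c(-c3cn([Si](C(C)C)(C(C)C)C(C)C)c4cc(CC=C(C)C)ccc34)c(OC)c1OC)cn2[Si](C(C)C)(C(C)C)C(C)C)(C(C)C)C(C)C
F6 | step 5 | (4-bromo-2,3,5,6-tetramethoxyphenyl)lithium | COc1c(Br)c(OC)c(OC)c([Li])c1OC
F7 | step 5 | 1-bromo-4-iodo-2,3,5,6-tetramethoxybenzene | COc1c(Br)c(OC)c(OC)c(I)c1OC
F8 | step 11 | (E)-N-[2-(phenylsulfonyl)ethyl]-2-{2,3,5,6-tetramethoxy-4-[6-(3-methylbut-2-en-1-yl)-1-(triisopropylsilyl)-1H-indol-3-yl]phenyl}ethen-1-amine | COc1c(/C=C/NCCS(=O)(=O)c2ccccc2)c(OC)c(OC)c(-c2cn([Si](C(C)C)(C(C)C)C(C)C)c3cc(CC=C(C)C)ccc23)c1OC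
F9 | step 11 | 1-[2-(phenylsulfonyl)ethyl]-3-{2,3,5,6-tetramethoxy-4-[6-(3-methylbut-2-en-1-yl)-1-(triisopropylsilyl)-1H-indol-3-yl]phenyl}-1H-indol-5-ol | Oc1ccc2c(c1)c(-c1c(OC)c(OC)c(-c3cn([Si](C(C)C)(C(C)C)C(C)C)c4cc(CC=C(C)C)ccc34)c(OC)c1OC)cn2CCS(=O)(=O)c1ccccc1
F10 | step 11 | 1-[2-(phenylsulfonyl)ethyl]-3-{2,3,5,6-tetramethoxy-4-[6-(3-methylbut-2-en-1-yl)-1H-indol-3-yl]phenyl}-1H-indol-5-ol | Oc1ccc2c(c1)c(-c1c(OC)c(OC)c(-c3c[nH]c4cc(CC=C(C)C)ccc34)c(OC)c1OC)cn2CCS(=O)(=O)c1ccccc1
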